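## Structural features

The target is an open-chain 8-O-4′ neolignan. Ring A (C1–C6, 3,4,5-trimethoxyphenyl) and ring B (C1′–C6′, 3′-methoxy) are two isolated benzene rings joined only by the bridge C7(=O)–C8–O–C4′, so no ring has to be closed. C8 is the only stereocentre (S); it carries H, the methyl group C9, the aryloxy oxygen and the aroyl carbon C7, and no neighbouring stereocentre is available for relay. The C8–H bond is activated twice, by the aryl ketone at C7 and by the geminal aryloxy group, so the finished ketone loses its configuration through the enol or enolate on contact with base or warm acid. Para to the ether oxygen, ring B carries the (E)-C7′=C8′–C9′H2–OMe cinnamyl methyl ether, an electron-rich styrene sensitive to acid (allyl cation), to metal hydrides and to quinone-type oxidants. The five methyl ethers are inert, and the oxygen patterns of rings A and B are those of cheap pyrogallol and guaiacol derivatives. Building either ring from open chains would therefore add complexity, and an aryne fails as well, because a 3-methoxyaryne takes its nucleophile meta to the methoxy group, the wrong carbon for C4′. The real difficulty is C8: it must be created in the absolute sense, and the C7 ketone must be released without base being present afterwards. The key step exploits the fact that C8 has exactly the substitution of the Markovnikov H/CHO adduct of a vinyl ether: C9 is an unfunctionalised methyl group (a former =CH2), the O–C4′ oxygen of ring B is a vinylic substituent that steers a metal to C8, and C7 is a single carbonyl carbon that can come from carbon monoxide.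

## Logic of the disconnections

**9 ⇒ 8.** No skeletal bond is cut; C7=O is taken back to C7–OH. The reason is the acidity of C8–H in 9. In 8 that hydrogen is an ordinary ether C–H, so every basic or hot operation can be placed before the ketone exists. The price is a throw-away carbinol centre at C7 whose configuration does not matter. The forward step must be a neutral oxidation that spares the C7′=C8′ alkene and the allylic C9′–O bond, and it must come last.

**8 ⇒ 6 + 7.** The aryl–alkenyl bond C1′–C7′ is cut. This removes the only other C=C bond from all earlier compounds, so the key step meets a single alkene. It also brings in C7′–C9′ with the 9′-methoxy group as one commercial piece with the E geometry fixed. Ring B is simplified to a bromoarene. The forward coupling must retain the alkene geometry and tolerate a free secondary alcohol.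

**6 ⇒ 3 + 4 (through 5).** The bond C1–C7 is cut, with ring A as nucleophile and C7 as an aldehyde carbon. The molecule falls into two halves of similar size, and ring A becomes a commercial bromide. The forward addition must outrun deprotonation of C8–H in 3 and must not exchange the ring B bromide.

**3 ⇒ 2 (key disconnection).** The bonds C7–C8 and C9–H are cut, and C7 leaves as carbon monoxide. In one sentence, the route is the asymmetric hydroformylation of the achiral aryl vinyl ether 2. The cut erases the only stereocentre and the carbonyl group together: 2 is flat, achiral and has no acidic hydrogen. In the usual plans the ether oxygen must displace a leaving group at a stereocentre; here it becomes the substituent that directs the metal to C8. The forward step must give branched regiochemistry, select one alkene face, and run in a neutral medium in which 3 keeps its configuration.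

**2 ⇒ 1.** The O–C8 bond is cut while C8 is still sp2. The 8-O-4′ linkage is thus made as a vinylic C–O bond with no stereochemical content, from a commodity phenol. The forward step must transfer vinyl rather than acetyl to the phenol oxygen and leave C–Br untouched.

## Other disconnections considered

**Alternative 1:** The cut that comes to mind first is C8–O, with C8 as an sp3 electrophile.
- Forward key step: Mitsunobu inversion of methyl (R)-lactate A2 by 2-methoxy-4-[(1E)-3-methoxyprop-1-en-1-yl]phenol A1. This gives methyl (2S)-2-{2-methoxy-4-[(1E)-3-methoxyprop-1-en-1-yl]phenoxy}propanoate A3. It is converted to the Weinreb amide (2S)-N-methoxy-2-{2-methoxy-4-[(1E)-3-methoxyprop-1-en-1-yl]phenoxy}-N-methylpropanamide A4, which acylates 5 to give 9.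
- Ground: the plan is sound, but the stereocentre is bought (from the unnatural lactate series) rather than made. It must then survive two operations with basic magnesium reagents while it sits α to a carbonyl group. The ketone is released in the quench of a basic mixture. A1 is not a commodity and needs its own sequence with phenol protection, so the count exceeds five steps. This is also the default plan and does not meet the first test.

**Alternative 2:** The cut is O–C4′, with ring B as the electrophile.
- Forward key step: SNAr of the alkoxide of (2S)-2-hydroxy-N-methoxy-N-methylpropanamide A5 on 4-fluoro-3-methoxybenzaldehyde A6, giving (2S)-2-(4-formyl-2-methoxyphenoxy)-N-methoxy-N-methylpropanamide A7. Configuration is retained because no bond to C8 is touched, so the natural lactate series fits 8S.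
- Ground: an alkoxide next to a carbonyl group is a weak nucleophile. The fluorine-bearing carbon is flanked by the donor 3′-methoxy group and activated only by the para formyl group. Heating with base in a dipolar solvent is therefore expected, which are the conditions under which C8–H of A7 exchanges. A7 also carries two competing carbonyl electrophiles, and C7′–C9′ would still need olefination, reduction and methylation. The route is longer and exposes C8 more.

**Alternative 3:** The cut is C8–O together with C8–H, at the carbene level.
- Forward key step: enantioselective O–H insertion of 2-diazo-1-(3,4,5-trimethoxyphenyl)propan-1-one A8 into phenol A1, with Rh2(OAc)4 and a chiral phosphoric acid, or CuOTf and a chiral spiro bis(oxazoline). This gives 9 directly.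
- Ground: it is the most convergent plan on paper, but a metal carbene with the C9 hydrogens next to it is prone to a 1,2-hydride shift. The electron-rich C7′=C8′ styrene of A1 is a competing cyclopropanation site. The configuration is fixed in a proton transfer to a ketone-derived enol, which is harder to control than in the diazoester series. Both partners need several steps, and the skeletal bond made is that of Alternative 1.

Key step: step 2

Assumption: (R,S)-BINAPHOS is taken to give the (S)-aldehyde from 2, parallel to its sense of induction on vinyl carboxylates. If the sense is opposite, the mirror-image ligand (S,R)-BINAPHOS is used and nothing else changes.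

## Steps

Step 1
Reactants: 1 4-bromo-2-methoxyphenol
Product: 2 4-bromo-1-(ethenyloxy)-2-methoxybenzene
Conditions: [Ir(cod)Cl]2 (1 mol %), Na2CO3 (1.0 equiv), vinyl acetate (3 equiv), toluene, 100 °C
Reagents that add atoms: vinyl acetate, C=COC(C)=O
Why: Iridium-catalysed transfer vinylation of a phenol, a well-established reaction type: the Ir–OAr species adds across vinyl acetate and β-acetoxy elimination releases the aryl vinyl ether while the carbonate takes up the acetic acid. The new C–O bond is to an sp2 carbon, so no stereochemistry is at stake, and the aryl bromide is not attacked by monovalent iridium under these conditions.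

Step 2
Reactants: 2 4-bromo-1-(ethenyloxy)-2-methoxybenzene
Product: 3 (2S)-2-(4-bromo-2-methoxyphenoxy)propanal
Conditions: Rh(acac)(CO)2 (0.5 mol %), (R,S)-BINAPHOS (2 mol %), CO/H2 (1:1, 40 bar), dry toluene, 40 °C; solvent removed, used crude
Reagents that add atoms: carbon monoxide, [C-]#[O+]
Why: This is a rhodium-catalysed asymmetric hydroformylation, a reaction type established for vinyl carboxylates, N-vinyl imides and aryl vinyl ethers. Rh(acac)(CO)2, the ligand and syngas form HRh(CO)2(BINAPHOS), a trigonal-bipyramidal hydride of monovalent rhodium with the phosphine arm equatorial and the phosphite arm apical; 2 replaces an equatorial CO, the hydride migrates to C9 while rhodium binds C8, CO inserts into the Rh–C8 bond with retention, and hydrogenolysis of the acyl releases 3. The step forms C7–C8 and C9–H and closes no ring. The branched regiochemistry is secured by the substrate, because the electronegative aryloxy oxygen on C8 stabilises the α-oxygenated alkyl–rhodium bond as in vinyl acetate, and low temperature under ample CO pressure makes the insertion irreversible so that the kinetic branched alkyl is trapped as the acyl. The C8 stereocentre is controlled by the ligand alone: its binaphthyl walls leave one quadrant open for the aryloxy group, so hydrogen and then the formyl carbon are delivered syn to the Re face of C8 (O > C9 > H), which corresponds to S. Chemoselectivity is secured by design, since 2 holds a single C=C bond and the C–Br bond is inert to monovalent rhodium under CO. The medium is neutral and aprotic, so 3 is not enolised, and it is carried on without chromatography.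

Step 3
Reactants: 3 (2S)-2-(4-bromo-2-methoxyphenoxy)propanal; 4 5-bromo-1,2,3-trimethoxybenzene
Product: 6 (2S)-2-(4-bromo-2-methoxyphenoxy)-1-(3,4,5-trimethoxyphenyl)propan-1-ol (both C7 epimers), via 3,4,5-trimethoxyphenylmagnesium bromide 5 (not isolated)
Conditions: 4, Mg, cat. I2, THF, reflux; then 3, THF, –78 °C; aq. NH4Cl
Reagents that add atoms: none
Why: Grignard formation and 1,2-addition to an α-oxygenated aldehyde; at –78 °C addition of an aryl Grignard reagent should outrun enolisation, as with O-protected lactaldehydes, so C8 is retained, and Br/Mg exchange at ring B is negligible at this temperature. The new C7 carbinol centre forms as a mixture of epimers (Felkin–Anh against chelate control), which is irrelevant because C7 becomes sp2 in step 5; the adduct of any linear aldehyde is removed here by chromatography.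

Step 4
Reactants: 6 (2S)-2-(4-bromo-2-methoxyphenoxy)-1-(3,4,5-trimethoxyphenyl)propan-1-ol (both C7 epimers); 7 2-[(1E)-3-methoxyprop-1-en-1-yl]-4,4,5,5-tetramethyl-1,3,2-dioxaborolane
Product: 8 (2S)-2-{2-methoxy-4-[(1E)-3-methoxyprop-1-en-1-yl]phenoxy}-1-(3,4,5-trimethoxyphenyl)propan-1-ol (both C7 epimers)
Conditions: Pd(dppf)Cl2 (3 mol %), K2CO3 (2.5 equiv), 1,4-dioxane/H2O, 80 °C
Reagents that add atoms: none
Why: Suzuki–Miyaura coupling of an aryl bromide with an (E)-alkenyl pinacol boronate, which retains the alkene geometry and tolerates a free alcohol. It is placed at the alcohol stage because C8–H is not acidic there, so warm aqueous carbonate cannot touch the stereocentre, and methoxide is too poor a leaving group for zerovalent palladium to ionise the new allylic ether.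

Step 5
Reactants: 8 (2S)-2-{2-methoxy-4-[(1E)-3-methoxyprop-1-en-1-yl]phenoxy}-1-(3,4,5-trimethoxyphenyl)propan-1-ol (both C7 epimers)
Product: 9 (2S)-2-{2-methoxy-4-[(1E)-3-methoxyprop-1-en-1-yl]phenoxy}-1-(3,4,5-trimethoxyphenyl)propan-1-one, the target
Conditions: Dess–Martin periodinane (1.2 equiv), CH2Cl2, 0 °C to rt
Reagents that add atoms: none
Why: Dess–Martin oxidation of a secondary benzylic alcohol by ligand exchange at iodine and removal of the C7 hydrogen by acetate, in a nearly neutral, non-aqueous medium; both C7 epimers converge on one ketone. No base able to enolise 9 is present, the styrene and the allylic ether are inert to the reagent, and no bond to C8 is touched, so the S configuration set in step 2 is delivered to the target.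

## Compound list

1 | 4-bromo-2-methoxyphenol | COc1cc(Br)ccc1O | starting material
2 | 4-bromo-1-(ethenyloxy)-2-methoxybenzene | C=COc1ccc(Br)cc1OC | intermediate
3 | (2S)-2-(4-bromo-2-methoxyphenoxy)propanal | COc1cc(Br)ccc1O[C@@H](C)C=O | intermediate
4 | 5-bromo-1,2,3-trimethoxybenzene | COc1cc(Br)cc(OC)c1OC | starting material
5 | 3,4,5-trimethoxyphenylmagnesium bromide | COc1cc([Mg]Br)cc(OC)c1OC | intermediate
6 | (2S)-2-(4-bromo-2-methoxyphenoxy)-1-(3,4,5-trimethoxyphenyl)propan-1-ol, both C7 epimers | COc1cc(Br)ccc1O[C@@H](C)C(O)c1cc(OC)c(OC)c(OC)c1 | intermediate
7 | 2-[(1E)-3-methoxyprop-1-en-1-yl]-4,4,5,5-tetramethyl-1,3,2-dioxaborolane | COC/C=C/B1OC(C)(C)C(C)(C)O1 | starting material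
8 | (2S)-2-{2-methoxy-4-[(1E)-3-methoxyprop-1-en-1-yl]phenoxy}-1-(3,4,5-trimethoxyphenyl)propan-1-ol, both C7 epimers | COC/C=C/c1ccc(O[C@@H](C)C(O)c2cc(OC)c(OC)c(OC)c2)c(OC)c1 | intermediate
9 | (2S)-2-{2-methoxy-4-[(1E)-3-methoxyprop-1-en-1-yl]phenoxy}-1-(3,4,5-trimethoxyphenyl)propan-1-one | COC/C=C/c1ccc(O[C@@H](C)C(=O)c2cc(OC)c(OC)c(OC)c2)c(OC)c1 | target

## Step count and risk

Total step count: 5. Longest linear sequence: 5 (1 → 2 → 3 → 6 → 8 → 9).

**Step 2 (key step).**
- Most likely failure: incomplete face selection, together with partial reversal of the hydride insertion by β-hydride elimination from the branched alkyl. Both would erode the enantiomeric purity and the branched preference.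
- A second failure mode concerns the linear alkyl, which holds the aryloxy group β to rhodium. β-Aryloxy elimination, like adventitious hydrolysis of 2, would release phenol that attacks the phosphite arm of the ligand and stops the catalyst.
- Fallback (another bond, known chemistry): it sets out from 1. Mitsunobu inversion of methyl (R)-lactate A2 (PPh3, DIAD, THF, 0 °C) gives methyl (2S)-2-(4-bromo-2-methoxyphenoxy)propanoate F1. DIBAL-H (toluene, –78 °C) reduces F1 to the aldehyde. The route is rejoined at 3.

**Step 3.**
- Most likely failure: deprotonation of C8–H of 3 by the basic aryl Grignard reagent in competition with addition. This would cause partial racemisation and aldol loss, aggravated by the use of crude 3.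
- Fallback (acyl substitution instead of carbonyl addition): it sets out from 3. Pinnick oxidation (NaClO2, NaH2PO4, 2-methylbut-2-ene, t-BuOH/H2O) gives (2S)-2-(4-bromo-2-methoxyphenoxy)propanoic acid F2. The enantiomeric purity of this acid could also be raised by crystallising its salt with 1-phenylethylamine. Coupling with MeNHOMe·HCl (EDC, N-methylmorpholine, CH2Cl2) gives (2S)-2-(4-bromo-2-methoxyphenoxy)-N-methoxy-N-methylpropanamide F3. Reagent 5 (THF, –20 °C, acidic quench) converts it to (2S)-2-(4-bromo-2-methoxyphenoxy)-1-(3,4,5-trimethoxyphenyl)propan-1-one F4. NaBH4 (MeOH, 0 °C) takes F4 to the epimeric alcohols. The route is rejoined at 6.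

**Step 5.**
- Most likely failure: attack of the oxidant, or of the acetic acid it releases, on the electron-rich cinnamyl methyl ether. Enolisation of the freshly formed ketone during work-up or on acidic silica is a second concern.
- Fallback (changed order of events): it sets out from 6. The oxidation is moved ahead of the coupling, so Dess–Martin periodinane converts 6 to the bromoketone F4 already described under step 3, in which no styrene is present. The chain is then attached last without any base by Stille coupling with tributyl[(1E)-3-methoxyprop-1-en-1-yl]stannane F5, made from methyl propargyl ether with Bu3SnH and AIBN at 80 °C. The coupling uses Pd(PPh3)4 in DMF at 80 °C. The route is rejoined at 9.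

**Step 1.**
- Most likely failure: acetyl transfer instead of vinyl transfer to the phenol oxygen, or slow turnover because of the ortho methoxy group.
- Fallback (sp3 alkylation and elimination instead of vinyl transfer): it sets out from 1. 1,2-Dibromoethane (K2CO3, MeCN, reflux) gives 4-bromo-1-(2-bromoethoxy)-2-methoxybenzene F6. E2 elimination with KOt-Bu (THF, 0 °C to rt) gives the vinyl ether. The route is rejoined at 2.

## Further compounds

F1 | step 2 | methyl (2S)-2-(4-bromo-2-methoxyphenoxy)propanoate | COc1cc(Br)ccc1O[C@@H](C)C(=O)OC
F2 | step 3 | (2S)-2-(4-bromo-2-methoxyphenoxy)propanoic acid | COc1cc(Br)ccc1O[C@@H](C)C(=O)O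
F3 | step 3 | (2S)-2-(4-bromo-2-methoxyphenoxy)-N-methoxy-N-methylpropanamide | COc1cc(Br)ccc1O[C@@H](C)C(=O)N(C)OC
F4 | step 3 | (2S)-2-(4-bromo-2-methoxyphenoxy)-1-(3,4,5-trimethoxyphenyl)propan-1-one | COc1cc(Br)ccc1O[C@@H](C)C(=O)c1cc(OC)c(OC)c(OC)c1
F5 | step 5 | tributyl[(1E)-3-methoxyprop-1-en-1-yl]stannane | CCCC[Sn](CCCC)(CCCC)/C=C/COC
F6 | step 1 | 4-bromo-1-(2-bromoethoxy)-2-methoxybenzene | COc1cc(Br)ccc1OCCBr
A1 | alternative 1 | 2-methoxy-4-[(1E)-3-methoxyprop-1-en-1-yl]phenol | COC/C=C/c1ccc(O)c(OC)c1
A2 | alternative 1 | methyl (R)-lactate | C[C@@H](O)C(=O)OC
A3 | alternative 1 | methyl (2S)-2-{2-methoxy-4-[(1E)-3-methoxyprop-1-en-1-yl]phenoxy}propanoate | COC/C=C/c1ccc(O[C@@H](C)C(=O)OC)c(OC)c1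
A4 | alternative 1 | (2S)-N-methoxy-2-{2-methoxy-4-[(1E)-3-methoxyprop-1-en-1-yl]phenoxy}-N-methylpropanamide | COC/C=C/c1ccc(O[C@@H](C)C(=O)N(C)OC)c(OC)c1
A5 | alternative 2 | (2S)-2-hydroxy-N-methoxy-N-methylpropanamide | C[C@H](O)C(=O)N(C)OC
A6 | alternative 2 | 4-fluoro-3-methoxybenzaldehyde | COc1cc(C=O)ccc1F
A7 | alternative 2 | (2S)-2-(4-formyl-2-methoxyphenoxy)-N-methoxy-N-methylpropanamide | COc1cc(C=O)ccc1O[C@@H](C)C(=O)N(C)OC
A8 | alternative 3 | 2-diazo-1-(3,4,5-trimethoxyphenyl)propan-1-one | CC(=[N+]=[N-])C(=O)c1cc(OC)c(OC)c(OC)c1
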